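**Plan**

1. The target is the C2-symmetric (3S,3'S,all-E) retro-carotenoid diol. Each ring is numbered C1 (CMe2), C2 (CH2), C3 (CHOH), C4 (=CH), C5 (=C-Me), C6 (ring carbon of the exocyclic C6=C7 bond); the chain runs C7–C15 and C15'–C7'.
2. Retrosynthesis: both C3–O bonds go back to ketones (diketone 22). C10=C11 and C10'=C11' are cut (double Wittig: C12 bis-ylide plus two C14 keto-aldehydes), then C8=C9 and C6=C7 (Wittig, vinylogous Horner–Wadsworth–Emmons) back to ring phosphonate 9. The ring of 9 is cut at C1–C2 and C4=C5 into a C2–C3–C4 acetone-type ylide and a C1–C6–C5 isopropylidene ketophosphonate.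
3. Enabling feature: with C3 as a ketone, each ring is a 3,5,5-trimethylcyclohex-2-enone. C3=O is 1,5 to a carbonyl at C5 through the quaternary C1 (Michael retron) and conjugated to C4=C5 (carbonyl-olefination retron). A phosphoryl group at C6 activates the acceptor and later delivers C6=C7.
4. Forward: the ring is made first by a [3+3] annulation that sets the quaternary C1, the C4=C5 alkene and the C3 oxygen together. C6=C7 and C8=C9 follow; the central C12 chain is built in two directions from glyoxal; both ends are joined at once.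
5. Stereochemistry: both C3 centres come from one reagent-controlled Corey–Bakshi–Shibata reduction in the last step. E-alkenes come from stabilised ylide and phosphonate olefinations and thermal equilibration.

Key step: step 3

Remark: the E/Z isomers about the exocyclic C6=C7 (C6'=C7') bonds are assumed to interconvert on heating at the ketone stage. Compounds 11, 12, 14 and 22 are therefore drawn as the E isomers, and this geometry is fixed by equilibration and crystallisation of 22.

**Step 1**
Reactants: 1 diethyl (2-oxopropyl)phosphonate; 2 acetone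
Product: 3 diethyl (4-methyl-2-oxopent-3-en-3-yl)phosphonate
Conditions: TiCl4, pyridine, THF, 0 °C → rt
Reagents that add atoms: none
Why: Knoevenagel condensation, in which TiCl4 activates acetone and, with pyridine, enolises the β-ketophosphonate, so that the hindered tetrasubstituted alkene forms and the water is bound by titanium; no stereo-element arises.

**Step 2**
Reactants: 4 1-(triphenylphosphoranylidene)propan-2-one
Product: 5 (2-ethoxyprop-1-en-1-yl)triphenylphosphonium tetrafluoroborate
Conditions: Et3O+ BF4−, CH2Cl2, 0 °C → rt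
Reagents that add atoms: triethyloxonium tetrafluoroborate, CC[O+](CC)CC.F[B-](F)(F)F
Why: O-alkylation of an acyl-stabilised ylide by the hard oxonium salt should give the β-ethoxyvinylphosphonium salt, whose methyl group (γ to phosphorus) is now acidic.

**Step 3**
Reactants: 5 (2-ethoxyprop-1-en-1-yl)triphenylphosphonium tetrafluoroborate; 3 diethyl (4-methyl-2-oxopent-3-en-3-yl)phosphonate
Product: 9 racemic diethyl (2,6,6-trimethyl-4-oxocyclohex-2-en-1-yl)phosphonate, via 2-ethoxyallylidene ylide 6 (not isolated), via open-chain keto ylide 7 (not isolated), via ethoxydiene phosphonate 8 (not isolated)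
Conditions: LiN(iPr)2, THF, −78 °C; add 3, −78 °C → reflux; then 1 M aq. HCl, THF, rt
Reagents that add atoms: water, O
Why: Ylide 6 adds through its terminal CH2 (γ) carbon to the β,β-dimethyl terminus of 3, which is activated by both the acetyl and the phosphoryl group, and so makes the C1–C2 bond and the quaternary C1; proton transfer from the new allylic CH2 to the phosphonate-stabilised enolate regenerates an ylide (7), whose carbon C4 attacks the methyl ketone carbon C5 in an intramolecular Wittig reaction that makes C4=C5 and gives dienol ether 8. Mild acid then protonates 8 at C2 and hydrolyses it to the conjugated enone 9, so the ethoxy group is only a mask for the C3 oxygen. The closest known reaction types are the cyclohexenone annulation of 2-alkoxyallylidenephosphoranes with enones and the cyclohexadiene annulation of allylidenephosphoranes with alkylidene acetoacetates, both Michael addition/intramolecular Wittig sequences. The single ring is closed by attack of the ylide carbon on a ketone whose C=O lies outside the forming six-membered ring (6-exo-trig), followed by collapse of the oxaphosphetane. No stereocentre of the target is set, since C6 is formed racemic and becomes sp2 in step 4. The step needs conjugate γ-addition in preference to α-attack, direct olefination of the acetyl group or deprotonation of a methyl group of 3, which the doubly activated, tetrasubstituted and cross-conjugated acceptor should secure, and the sense of ring closure is fixed because only C4 carries phosphorus.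

**Step 4**
Reactants: 9 racemic diethyl (2,6,6-trimethyl-4-oxocyclohex-2-en-1-yl)phosphonate; 10 2,2-dimethoxyacetaldehyde (dried from the commercial aqueous solution)
Product: 12 (2E)-2-(2,6,6-trimethyl-4-oxocyclohex-2-en-1-ylidene)acetaldehyde, via dienone dimethyl acetal 11 (not isolated)
Conditions: KOtBu, THF, 0 °C; add 10, 0 °C → rt; then 1 M aq. HCl, THF, rt
Reagents that add atoms: water, O
Why: Vinylogous Horner–Wadsworth–Emmons olefination, in which the C6–H of 9 (α to phosphorus, γ to the enone) is removed, the dienolate adds through C6 to the small activated aldehyde and only this adduct can lose diethyl phosphate, so that C6=C7 forms with the chain expected on the side away from the in-plane C5 methyl group (E), and acid then frees the aldehyde.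

**Step 5**
Reactants: 12 (2E)-2-(2,6,6-trimethyl-4-oxocyclohex-2-en-1-ylidene)acetaldehyde; 13 2-(triphenylphosphoranylidene)propanal
Product: 14 (2E,4E)-2-methyl-4-(2,6,6-trimethyl-4-oxocyclohex-2-en-1-ylidene)but-2-enal
Conditions: PhMe, 70 °C
Reagents that add atoms: none
Why: Wittig reaction with a formyl-stabilised ylide, which should react with the aldehyde and not with the ring ketone and give the E trisubstituted enal (C8=C9).

**Step 6**
Reactants: 15 ethyl (2E)-4-(diethoxyphosphoryl)-3-methylbut-2-enoate (2 equiv); 16 1,4-dioxane-2,3-diol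
Product: 18 diethyl (2E,4E,6E,8E)-3,8-dimethyldeca-2,4,6,8-tetraenedioate, via glyoxal 17 (not isolated)
Conditions: LiOH·H2O, 4 Å molecular sieves, THF, rt → reflux; recrystallisation
Reagents that add atoms: none
Why: Two-directional Horner–Wadsworth–Emmons olefination, in which the hemiacetal 16 opens under base to glyoxal 17 and both aldehyde groups react with the carbanion of 15 at the carbon next to phosphorus, so that the disubstituted C14=C15 and C15'=C14' bonds should form E.

**Step 7**
Reactants: 18 diethyl (2E,4E,6E,8E)-3,8-dimethyldeca-2,4,6,8-tetraenedioate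
Product: 19 (2E,4E,6E,8E)-3,8-dimethyldeca-2,4,6,8-tetraene-1,10-diol
Conditions: iBu2AlH, CH2Cl2, −78 → 0 °C; aq. potassium sodium tartrate
Reagents that add atoms: none
Why: 1,2-Reduction of both conjugated esters to the allylic alcohols by the aluminium hydride at low temperature should leave the tetraene untouched.

**Step 8**
Reactants: 19 (2E,4E,6E,8E)-3,8-dimethyldeca-2,4,6,8-tetraene-1,10-diol
Product: 20 [(2E,4E,6E,8E)-3,8-dimethyldeca-2,4,6,8-tetraene-1,10-diyl]bis(triphenylphosphonium) dibromide
Conditions: Ph3P·HBr, MeOH, rt, dark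
Reagents that add atoms: triphenylphosphine hydrobromide, [Br-].c1ccc(cc1)[PH+](c1ccccc1)c1ccccc1
Why: Phosphonium salt formation from allylic alcohols, in which HBr ionises each primary allylic alcohol and triphenylphosphine captures the delocalised cation at the terminal carbon, which keeps the tetraene conjugated.

**Step 9**
Reactants: 20 [(2E,4E,6E,8E)-3,8-dimethyldeca-2,4,6,8-tetraene-1,10-diyl]bis(triphenylphosphonium) dibromide; 14 (2E,4E)-2-methyl-4-(2,6,6-trimethyl-4-oxocyclohex-2-en-1-ylidene)but-2-enal (2 equiv)
Product: 22 (6E,6'E)-4',5'-didehydro-4,5'-retro-β,β-carotene-3,3'-dione (rhodoxanthin), via bis-ylide 21 (not isolated)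
Conditions: 1,2-epoxybutane, EtOH/CH2Cl2, reflux, dark; crystallisation
Reagents that add atoms: none
Why: Two-directional Wittig olefination, in which the epoxide takes up HBr and so generates bis-ylide 21 without strong base, 21 should react at C11 and C11' with the aldehyde groups of two molecules of 14 in preference to the ring ketones, and heating should isomerise Z bonds (C10=C11, C6=C7) towards the all-E isomer, which is expected to crystallise.

**Step 10**
Reactants: 22 (6E,6'E)-4',5'-didehydro-4,5'-retro-β,β-carotene-3,3'-dione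
Product: 23 (3S,3'S,6E,6'E)-4',5'-didehydro-4,5'-retro-β,β-carotene-3,3'-diol (target)
Conditions: (R)-1-methyl-3,3-diphenyltetrahydro-1H,3H-pyrrolo[1,2-c][1,3,2]oxazaborole, catecholborane, CH2Cl2/PhMe, −40 °C, dark; MeOH, then dilute aq. NaOH wash
Reagents that add atoms: none
Why: Corey–Bakshi–Shibata reduction, in which each ring ketone should bind to the boron of the (R)-catalyst with the polyenyl-substituted sp2 carbon C4 as the large group and CH2 (C2) as the small group, so that hydride is delivered to the face that gives the 3S and 3'S alcohols (reagent control, both centres in one operation), while the cyclic s-trans enones allow only 1,2-reduction and the acid-free work-up protects the polyenylic alcohols.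

**Compound list**

1 | diethyl (2-oxopropyl)phosphonate | CCOP(=O)(CC(C)=O)OCC | starting material
2 | acetone | CC(C)=O | starting material
3 | diethyl (4-methyl-2-oxopent-3-en-3-yl)phosphonate | CCOP(=O)(OCC)C(C(C)=O)=C(C)C | intermediate
4 | 1-(triphenylphosphoranylidene)propan-2-one | CC(=O)C=P(c1ccccc1)(c1ccccc1)c1ccccc1 | starting material
5 | (2-ethoxyprop-1-en-1-yl)triphenylphosphonium tetrafluoroborate | CCOC(C)=C[P+](c1ccccc1)(c1ccccc1)c1ccccc1.F[B-](F)(F)F | intermediate
6 | (2-ethoxyprop-2-en-1-ylidene)triphenylphosphorane (not isolated) | C=C(OCC)C=P(c1ccccc1)(c1ccccc1)c1ccccc1 | intermediate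
7 | diethyl [6-ethoxy-4,4-dimethyl-2-oxo-7-(triphenylphosphoranylidene)hept-5-en-3-yl]phosphonate (not isolated) | CCOC(C=P(c1ccccc1)(c1ccccc1)c1ccccc1)=CC(C)(C)C(C(C)=O)P(=O)(OCC)OCC | intermediate
8 | racemic diethyl (4-ethoxy-2,6,6-trimethylcyclohexa-2,4-dien-1-yl)phosphonate (not isolated) | CCOC1=CC(C)(C)C(P(=O)(OCC)OCC)C(C)=C1 | intermediate
9 | racemic diethyl (2,6,6-trimethyl-4-oxocyclohex-2-en-1-yl)phosphonate | CCOP(=O)(OCC)C1C(C)=CC(=O)CC1(C)C | intermediate
10 | 2,2-dimethoxyacetaldehyde | COC(OC)C=O | starting material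
11 | 4-[(1E)-2,2-dimethoxyethylidene]-3,5,5-trimethylcyclohex-2-en-1-one (not isolated) | COC(OC)/C=C1/C(C)=CC(=O)CC1(C)C | intermediate
12 | (2E)-2-(2,6,6-trimethyl-4-oxocyclohex-2-en-1-ylidene)acetaldehyde | O=C/C=C1/C(C)=CC(=O)CC1(C)C | intermediate
13 | 2-(triphenylphosphoranylidene)propanal | CC(C=O)=P(c1ccccc1)(c1ccccc1)c1ccccc1 | starting material
14 | (2E,4E)-2-methyl-4-(2,6,6-trimethyl-4-oxocyclohex-2-en-1-ylidene)but-2-enal | O=C/C(C)=C/C=C1/C(C)=CC(=O)CC1(C)C | intermediate
15 | ethyl (2E)-4-(diethoxyphosphoryl)-3-methylbut-2-enoate | CCOC(=O)/C=C(\C)CP(=O)(OCC)OCC | starting material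
16 | 1,4-dioxane-2,3-diol | OC1OCCOC1O | starting material
17 | glyoxal (not isolated) | O=CC=O | intermediate
18 | diethyl (2E,4E,6E,8E)-3,8-dimethyldeca-2,4,6,8-tetraenedioate | CCOC(=O)/C=C(C)/C=C/C=C/C(C)=C/C(=O)OCC | intermediate
19 | (2E,4E,6E,8E)-3,8-dimethyldeca-2,4,6,8-tetraene-1,10-diol | OC/C=C(C)/C=C/C=C/C(C)=C/CO | intermediate
20 | [(2E,4E,6E,8E)-3,8-dimethyldeca-2,4,6,8-tetraene-1,10-diyl]bis(triphenylphosphonium) dibromide | [Br-].[Br-].c1ccccc1[P+](c1ccccc1)(c1ccccc1)C/C=C(C)/C=C/C=C/C(C)=C/C[P+](c1ccccc1)(c1ccccc1)c1ccccc1 | intermediate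
21 | [(2E,4E,6E,8E)-3,8-dimethyldeca-2,4,6,8-tetraene-1,10-diylidene]bis(triphenylphosphorane) (not isolated) | c1ccccc1P(c1ccccc1)(c1ccccc1)=C/C=C(C)/C=C/C=C/C(C)=C/C=P(c1ccccc1)(c1ccccc1)c1ccccc1 | intermediate
22 | (6E,6'E)-4',5'-didehydro-4,5'-retro-β,β-carotene-3,3'-dione (rhodoxanthin) | CC1=CC(=O)CC(C)(C)\C1=C/C=C(C)/C=C/C=C(C)/C=C/C=C/C(C)=C/C=C/C(C)=C/C=C1/C(C)=CC(=O)CC1(C)C | intermediate
23 | (3S,3'S,6E,6'E)-4',5'-didehydro-4,5'-retro-β,β-carotene-3,3'-diol, all chain double bonds E | CC1=C[C@@H](O)CC(C)(C)\C1=C/C=C(C)/C=C/C=C(C)/C=C/C=C/C(C)=C/C=C/C(C)=C/C=C1/C(C)=C[C@@H](O)CC1(C)C | target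

**Step count and risks**

Total step count: 10. Longest linear sequence: 6 steps (steps 1, 3, 4, 5, 9, 10).

Steps most likely to fail:

1. Step 4. The C6 carbanion is flanked by the quaternary C1 and the substituted C5, so addition to the aldehyde may be too slow or may take place reversibly at C4 only; the geometry of the new C6=C7 bond may also be poorly controlled. Fallback (sets out from 9, comes back at 12): the carbanion of 9 is oxygenated (KOtBu, O2, THF), and the α-hydroperoxy phosphonate collapses to 2,6,6-trimethylcyclohex-2-ene-1,4-dione F1. Ketalisation with ethane-1,2-diol and TsOH, with azeotropic removal of water, should occur at the unhindered carbonyl (C3) and give 7,9,9-trimethyl-1,4-dioxaspiro[4.5]dec-6-en-8-one F2. 1,2-Addition of (Z)-2-ethoxyvinyllithium (from the tributylstannane and BuLi, THF, −78 °C) to the hindered ketone gives racemic 8-[(Z)-2-ethoxyethenyl]-7,9,9-trimethyl-1,4-dioxaspiro[4.5]dec-6-en-8-ol F3. Aqueous HCl in THF then converts the β-ethoxyvinyl carbinol into the enal by loss of water and removes the ketal, which gives 12.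

2. Step 3. The ylide may act as a base towards the methyl groups of 3, or the Michael adduct may fail to transfer the proton and close the ring. Fallback (sets out from 3, comes back at 9): Mukaiyama–Michael addition of 2-(trimethylsilyloxy)propene to 3 (TiCl4, CH2Cl2, −78 °C) gives racemic diethyl (4,4-dimethyl-2,6-dioxoheptan-3-yl)phosphonate F4. Intramolecular aldol condensation (pyrrolidine, AcOH, PhMe, heat), in which the methyl group of the unhindered ketone attacks the ketone next to phosphorus, gives 9.

3. Step 10. Facial discrimination may be insufficient, because the CH2 side carries the neighbouring quaternary carbon; 22 may be poorly soluble at low temperature; the borane may add to the polyene. Fallback (sets out from 11, isolated after a neutral work-up of step 4, comes back at 23): the same Corey–Bakshi–Shibata reduction on the small dienone gives (1S,4E)-4-(2,2-dimethoxyethylidene)-3,5,5-trimethylcyclohex-2-en-1-ol F5, which can be enriched before use. Silylation (tert-butyldimethylsilyl chloride, imidazole, DMF) gives the silyl ether F6. Acetal cleavage under nearly neutral conditions (catalytic I2, acetone, rt) gives (2E)-2-[(4S)-4-(tert-butyldimethylsilyloxy)-2,6,6-trimethylcyclohex-2-en-1-ylidene]acetaldehyde F7. Wittig reaction with 13 gives (2E,4E)-4-[(4S)-4-(tert-butyldimethylsilyloxy)-2,6,6-trimethylcyclohex-2-en-1-ylidene]-2-methylbut-2-enal F8. Double Wittig reaction of two molecules of F8 with 20 (via 21, 1,2-epoxybutane, EtOH, reflux) gives the 3,3'-bis(tert-butyldimethylsilyl) ether of 23 F9. Bu4NF in THF at 0 °C then gives 23 without contact with acid.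

**Further compounds**

F1 | step 4 | 2,6,6-trimethylcyclohex-2-ene-1,4-dione | CC1=CC(=O)CC(C)(C)C1=O
F2 | step 4 | 7,9,9-trimethyl-1,4-dioxaspiro[4.5]dec-6-en-8-one | CC1=CC2(CC(C)(C)C1=O)OCCO2
F3 | step 4 | racemic 8-[(Z)-2-ethoxyethenyl]-7,9,9-trimethyl-1,4-dioxaspiro[4.5]dec-6-en-8-ol | CCO/C=C\C1(O)C(C)=CC2(CC1(C)C)OCCO2
F4 | step 3 | racemic diethyl (4,4-dimethyl-2,6-dioxoheptan-3-yl)phosphonate | CCOP(=O)(OCC)C(C(C)=O)C(C)(C)CC(C)=O
F5 | step 10 | (1S,4E)-4-(2,2-dimethoxyethylidene)-3,5,5-trimethylcyclohex-2-en-1-ol | COC(OC)/C=C1/C(C)=C[C@@H](O)CC1(C)C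
F6 | step 10 | tert-butyl{[(1S,4E)-4-(2,2-dimethoxyethylidene)-3,5,5-trimethylcyclohex-2-en-1-yl]oxy}dimethylsilane | COC(OC)/C=C1/C(C)=C[C@@H](O[Si](C)(C)C(C)(C)C)CC1(C)C
F7 | step 10 | (2E)-2-[(4S)-4-(tert-butyldimethylsilyloxy)-2,6,6-trimethylcyclohex-2-en-1-ylidene]acetaldehyde | O=C/C=C1/C(C)=C[C@@H](O[Si](C)(C)C(C)(C)C)CC1(C)C
F8 | step 10 | (2E,4E)-4-[(4S)-4-(tert-butyldimethylsilyloxy)-2,6,6-trimethylcyclohex-2-en-1-ylidene]-2-methylbut-2-enal | O=C/C(C)=C/C=C1/C(C)=C[C@@H](O[Si](C)(C)C(C)(C)C)CC1(C)C
F9 | step 10 | (3S,3'S,6E,6'E)-3,3'-bis(tert-butyldimethylsilyloxy)-4',5'-didehydro-4,5'-retro-β,β-carotene | CC1=C[C@@H](O[Si](C)(C)C(C)(C)C)CC(C)(C)\C1=C/C=C(C)/C=C/C=C(C)/C=C/C=C/C(C)=C/C=C/C(C)=C/C=C1/C(C)=C[C@@H](O[Si](C)(C)C(C)(C)C)CC1(C)C
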